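Everything rests on a cyclobutanone that the target does not contain. A ketoketene (C4=C1=O, carrying the C5–C9 chain) and a cis-propenyl benzyl ether (C2=C3) combine in a thermal [2+2] cycloaddition that forms C1–C2 and C3–C4 at once and sets the contiguous C2/C3/C4 stereotriad of the δ-lactone ring, including quaternary C4. The step exploits that C1 (lactone carbonyl) and C4 (ring-fusion carbon carrying the pyran oxygen) are 1,4-related, oxygen-bound carbons: Baeyer–Villiger cleavage of the temporary C1–C4 bond installs that oxygen on C4 with retention. Oxymercuration then closes the tetrahydropyran ring, acid closes the lactone, and the side chain comes last.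

Key step: step 8

Remark: atoms are labelled along the chain (C1 lactone carbonyl, C2 its methyl-bearing α-carbon, C3 acetoxy carbon, C4 quaternary ring-fusion carbon, C5 ring-fusion CH–O, C6/C7/C8 remaining pyran carbons, C9 methyl on C8), and compound numbers stand without the letter C. The cis C2-methyl/C3-oxygen relationship is assumed configurationally stable once set, since no later step uses a base able to enolize the carboxylate or the lactone.

Step 1
Reactants: 1 (R)-4-benzyl-3-propanoyloxazolidin-2-one; 2 propanal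
Product: 3 (R)-4-benzyl-3-[(2R,3S)-3-hydroxy-2-methylpentanoyl]oxazolidin-2-one
Conditions: Bu2BOTf, iPr2NEt, CH2Cl2, −78 → 0 °C; then H2O2, MeOH, pH 7 buffer
Reagents that add atoms: none
Why: Evans syn-aldol through the Z boron enolate and a chair transition state; the auxiliary sets the methyl-bearing centre (future C4), which serves later only as a relay and is erased in step 8.

Step 2
Reactants: 3
Product: 4 (R)-4-benzyl-3-[(R)-2-methyl-3-oxopentanoyl]oxazolidin-2-one
Conditions: SO3·pyridine, DMSO, iPr2NEt, CH2Cl2, −10 °C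
Reagents that add atoms: none
Why: Parikh–Doering oxidation; the methine between the two carbonyls should not epimerize because allylic strain keeps its C–H bond out of alignment with both carbonyls.

Step 3
Reactants: 4; 5 acrolein
Product: 6 (R)-4-benzyl-3-[(2R,4R,5S)-5-hydroxy-2,4-dimethyl-3-oxohept-6-enoyl]oxazolidin-2-one
Conditions: TiCl4, iPr2NEt, CH2Cl2, −78 °C; then 5, −78 → −40 °C
Reagents that add atoms: none
Why: Evans β-ketoimide aldol; the chlorotitanium Z-enolate forms on the ethyl side and adds to acrolein through a chair in which the C4 methyl centre directs the syn,syn array, setting C6 and C7.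

Step 4
Reactants: 6
Product: 7 (R)-4-benzyl-3-[(2R,3S,4R,5S)-3,5-dihydroxy-2,4-dimethylhept-6-enoyl]oxazolidin-2-one
Conditions: Zn(BH4)2, CH2Cl2/Et2O, −78 → −20 °C; used directly
Reagents that add atoms: none
Why: Chelation-controlled reduction of the β-hydroxy ketone (zinc bridges OH and C=O, hydride comes from the face away from the C6 methyl) should give the 1,3-syn diol and set C5.

Step 5
Reactants: 7
Product: 8 (R)-4-benzyl-3-[(2R,3S,4R,5S)-3,5-bis(tert-butyldimethylsilyloxy)-2,4-dimethylhept-6-enoyl]oxazolidin-2-one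
Conditions: TBSOTf, 2,6-lutidine, CH2Cl2, −78 → 0 °C
Reagents that add atoms: tert-butyldimethylsilyl triflate (TBSOTf), CC(C)(C)[Si](C)(C)OS(=O)(=O)C(F)(F)F
Why: Silylation of both secondary hydroxyls blocks lactonization onto the imide and keeps O5 masked until the pyran has been closed.

Step 6
Reactants: 8
Product: 9 (2R,3S,4R,5S)-3,5-bis(tert-butyldimethylsilyloxy)-2,4-dimethylhept-6-enoic acid
Conditions: LiOH, H2O2, THF/H2O, 0 °C; then Na2SO3; pH 3
Reagents that add atoms: hydrogen peroxide (as LiOOH), OO
Why: Hydroperoxide attacks the exocyclic imide carbonyl selectively (auxiliary cleavage), releasing the acid without touching the silyl ethers or the alkene.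

Step 7
Reactants: 10 allyl benzyl ether
Product: 11 (Z)-benzyl prop-1-enyl ether
Conditions: KOtBu (cat.), DMSO, 25 °C
Reagents that add atoms: none
Why: Base-mediated allyl-to-propenyl ether isomerization; protonation of the potassium-bridged cisoid allyl anion gives the cis enol ether under kinetic control.

Step 8
Reactants: 9; 11
Product: 14 (2R,3S,4R)-3-(benzyloxy)-2-[(1S,2R,3S)-1,3-bis(tert-butyldimethylsilyloxy)-2-methylpent-4-enyl]-2,4-dimethylcyclobutan-1-one, via acid chloride 12 (not isolated), via ketoketene 13 (not isolated)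
Conditions: 1-chloro-N,N,2-trimethylprop-1-en-1-amine, CH2Cl2, 0 → 25 °C; then Et3N, 11 (5–10 equiv), toluene, 90 °C, sealed tube
Reagents that add atoms: none
Why: Dehydrochlorination of 12 gives ketoketene 13; the nucleophilic β-carbon C2 of the cis enol ether attacks the electrophilic ketene carbon C1 in the ketene plane from the side of the small methyl group, and the resulting enolate carbon C4 closes onto the oxocarbenium carbon C3 (asynchronous thermal [2+2], the classical ketene–enol ether cyclobutanone synthesis). The four-membered ring is closed by cycloaddition, in stepwise terms a 4-(enolendo)-exo-trig collapse of C4 onto C3. C2 and C3 keep the cis geometry of the enol ether (suprafacial on the alkene), and the rule that the larger ketene substituent ends cis to the alkoxy group places the C5 chain cis to OBn and the C4 methyl trans, which is the all-cis C2/C3/C4 array the lactone needs. The absolute sense at C4 is relayed from C5: allylic strain should hold C5–H in the plane of the C1=C4 unit, so that C3 bonds anti to the C6 branch, past the silyloxy group. The step needs regioselectivity (secured by polarity: C2 nucleophilic, C1 electrophilic), chemoselectivity for the electron-rich enol ether over the deactivated allylic-silyloxy vinyl group and over ketene dimerization (excess 11; the cis ether reacts faster than any trans isomer), and the facial selectivity just described, which is the least secure element.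

Step 9
Reactants: 14
Product: 15 (3R,4S,5R)-4-(benzyloxy)-5-[(1S,2R,3S)-1,3-bis(tert-butyldimethylsilyloxy)-2-methylpent-4-enyl]-3,5-dimethyloxolan-2-one
Conditions: mCPBA, NaHCO3, CH2Cl2, 0 °C
Reagents that add atoms: meta-chloroperoxybenzoic acid (mCPBA), OOC(=O)c1cccc(Cl)c1
Why: Baeyer–Villiger oxidation of the strained cyclobutanone; the quaternary C4 should migrate in preference to C2 and with retention, so the future pyran oxygen arrives on C4 with the right configuration, while the monosubstituted alkene is left alone.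

Step 10
Reactants: 15
Product: 18 (2R,3S)-3-(benzyloxy)-3-[(2R,3S,4R,5R,6S)-3,5-bis(tert-butyldimethylsilyloxy)-2,4,6-trimethyloxan-2-yl]-2-methylpropanoic acid, via lithium carboxylate 16 (not isolated), via organomercury acetate 17 (not isolated)
Conditions: LiOH, THF/H2O, 25 °C; AcOH to pH 7; Hg(OAc)2, 25 °C; NaOH, NaBH4, 0 °C; then 1 M HCl to pH 3
Reagents that add atoms: lithium hydroxide, [Li+].[OH-]
Why: Saponification frees the tertiary C4 hydroxyl as the only free OH, which adds to the mercurinium ion at the internal carbon C8 (6-exo Markovnikov intramolecular oxymercuration); a chair with the C5–C7 substituents equatorial, in which the quaternary C4 forces the CH2Hg group equatorial, sets C8, and NaBH4 replaces mercury by hydrogen.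

Step 11
Reactants: 18
Product: 19 (2R,3S)-3-[(2R,3S,4R,5R,6S)-3,5-bis(tert-butyldimethylsilyloxy)-2,4,6-trimethyloxan-2-yl]-3-hydroxy-2-methylpropanoic acid
Conditions: H2 (1 atm), Pd(OH)2/C, EtOAc, 25 °C
Reagents that add atoms: none
Why: Hydrogenolysis of the benzyl ether, done at the only stage where no alkene is present; silyl ethers are stable in ethyl acetate.

Step 12
Reactants: 19
Product: 20 (2R,3S)-3-acetoxy-3-[(2R,3S,4R,5R,6S)-3,5-bis(tert-butyldimethylsilyloxy)-2,4,6-trimethyloxan-2-yl]-2-methylpropanoic acid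
Conditions: Ac2O, Et3N, DMAP (cat.), CH2Cl2, 0 → 25 °C; aqueous NaHCO3 then pH 3 work-up
Reagents that add atoms: acetic anhydride, CC(=O)OC(C)=O
Why: DMAP-catalysed acetylation of the only free hydroxyl (O3); the transient mixed anhydride at the carboxyl group is hydrolysed on work-up.

Step 13
Reactants: 20
Product: 22 (3R,4S,4aS,6S,7R,8R,8aS)-7-hydroxy-3,4a,6,8-tetramethyl-2-oxooctahydropyrano[3,2-b]pyran-4-yl acetate, via dihydroxy acid 21 (not isolated)
Conditions: HF (48% aq), MeCN, 25 °C; then CSA (cat.), toluene, 40 °C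
Reagents that add atoms: none
Why: Fluoride-acid cleavage of both silyl ethers, then acid-catalysed lactonization of the equatorial C5 hydroxyl onto C1 to the trans-fused δ-lactone; O7–H cannot lactonize (eight-membered ring) and the acetate tolerates the acidic medium.

Step 14
Reactants: 23 propiolic acid; 24 tributyltin hydride
Product: 26 (Z)-3-(tributylstannyl)prop-2-enoic acid, via stannyl ester 25 (not isolated)
Conditions: Bu3SnH (2.1 equiv), THF, 0 → 25 °C; then 1 M HCl, Et2O, 0 °C (brief)
Reagents that add atoms: none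
Why: The first equivalent forms the stannyl carboxylate and the second adds anti across the alkyne (hydrostannation), the Sn···O contact favouring the cis β-stannyl acrylate; dilute acid cleaves only the Sn–O bond.

Step 15
Reactants: 22; 26
Product: 27 (3R,4S,4aS,6S,7R,8R,8aS)-4-acetoxy-3,4a,6,8-tetramethyl-2-oxooctahydropyrano[3,2-b]pyran-7-yl (Z)-3-(tributylstannyl)prop-2-enoate
Conditions: 2,4,6-trichlorobenzoyl chloride, Et3N, THF, 25 °C; then 22, DMAP, toluene, 25 °C
Reagents that add atoms: none
Why: Yamaguchi esterification through the mixed anhydride acylates the single free, hindered secondary hydroxyl (O7) without touching the alkene geometry.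

Step 16
Reactants: 27; 28 heptanoyl chloride
Product: 29 Botcinin J, (3R,4S,4aS,6S,7R,8R,8aS)-4-acetoxy-3,4a,6,8-tetramethyl-2-oxooctahydropyrano[3,2-b]pyran-7-yl (Z)-4-oxodec-2-enoate
Conditions: PdCl2(MeCN)2 (5 mol%), THF, 25 → 50 °C, dark
Reagents that add atoms: none
Why: Stille acylation; the acylpalladium chloride from 28 transmetalates with the vinylstannane and reductive elimination should proceed with retention of the cis geometry under neutral conditions, giving the (Z)-4-oxo-2-enoate last.

Compound list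
1 | (R)-4-benzyl-3-propanoyloxazolidin-2-one | CCC(=O)N1[C@H](Cc2ccccc2)COC1=O | starting material
2 | propanal | CCC=O | starting material
3 | (R)-4-benzyl-3-[(2R,3S)-3-hydroxy-2-methylpentanoyl]oxazolidin-2-one | O=C([C@H](C)[C@@H](O)CC)N1[C@H](Cc2ccccc2)COC1=O | intermediate
4 | (R)-4-benzyl-3-[(R)-2-methyl-3-oxopentanoyl]oxazolidin-2-one | O=C([C@H](C)C(=O)CC)N1[C@H](Cc2ccccc2)COC1=O | intermediate
5 | acrolein (prop-2-enal) | C=CC=O | starting material
6 | (R)-4-benzyl-3-[(2R,4R,5S)-5-hydroxy-2,4-dimethyl-3-oxohept-6-enoyl]oxazolidin-2-one | O=C([C@H](C)C(=O)[C@H](C)[C@@H](O)C=C)N1[C@H](Cc2ccccc2)COC1=O | intermediate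
7 | (R)-4-benzyl-3-[(2R,3S,4R,5S)-3,5-dihydroxy-2,4-dimethylhept-6-enoyl]oxazolidin-2-one | O=C([C@H](C)[C@@H](O)[C@H](C)[C@@H](O)C=C)N1[C@H](Cc2ccccc2)COC1=O | intermediate
8 | (R)-4-benzyl-3-[(2R,3S,4R,5S)-3,5-bis(tert-butyldimethylsilyloxy)-2,4-dimethylhept-6-enoyl]oxazolidin-2-one | O=C([C@H](C)[C@@H](O[Si](C)(C)C(C)(C)C)[C@H](C)[C@@H](O[Si](C)(C)C(C)(C)C)C=C)N1[C@H](Cc2ccccc2)COC1=O | intermediate
9 | (2R,3S,4R,5S)-3,5-bis(tert-butyldimethylsilyloxy)-2,4-dimethylhept-6-enoic acid | OC(=O)[C@H](C)[C@@H](O[Si](C)(C)C(C)(C)C)[C@H](C)[C@@H](O[Si](C)(C)C(C)(C)C)C=C | intermediate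
10 | allyl benzyl ether | C=CCOCc1ccccc1 | starting material
11 | (Z)-benzyl prop-1-enyl ether | C/C=C\OCc1ccccc1 | intermediate
12 | (2R,3S,4R,5S)-3,5-bis(tert-butyldimethylsilyloxy)-2,4-dimethylhept-6-enoyl chloride (not isolated) | O=C(Cl)[C@H](C)[C@@H](O[Si](C)(C)C(C)(C)C)[C@H](C)[C@@H](O[Si](C)(C)C(C)(C)C)C=C | intermediate
13 | ketoketene (3S,4R,5S)-3,5-bis(tert-butyldimethylsilyloxy)-2,4-dimethylhepta-1,6-dien-1-one (not isolated) | O=C=C(C)[C@@H](O[Si](C)(C)C(C)(C)C)[C@H](C)[C@@H](O[Si](C)(C)C(C)(C)C)C=C | intermediate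
14 | (2R,3S,4R)-3-(benzyloxy)-2-[(1S,2R,3S)-1,3-bis(tert-butyldimethylsilyloxy)-2-methylpent-4-enyl]-2,4-dimethylcyclobutan-1-one | O=C1[C@H](C)[C@H](OCc2ccccc2)[C@]1(C)[C@@H](O[Si](C)(C)C(C)(C)C)[C@H](C)[C@@H](O[Si](C)(C)C(C)(C)C)C=C | intermediate
15 | (3R,4S,5R)-4-(benzyloxy)-5-[(1S,2R,3S)-1,3-bis(tert-butyldimethylsilyloxy)-2-methylpent-4-enyl]-3,5-dimethyloxolan-2-one | O=C1[C@H](C)[C@H](OCc2ccccc2)[C@@](C)(O1)[C@@H](O[Si](C)(C)C(C)(C)C)[C@H](C)[C@@H](O[Si](C)(C)C(C)(C)C)C=C | intermediate
16 | lithium (2R,3S,4R,5S,6R,7S)-3-(benzyloxy)-5,7-bis(tert-butyldimethylsilyloxy)-4-hydroxy-2,4,6-trimethylnon-8-enoate (not isolated) | [Li+].[O-]C(=O)[C@H](C)[C@H](OCc1ccccc1)[C@@](C)(O)[C@@H](O[Si](C)(C)C(C)(C)C)[C@H](C)[C@@H](O[Si](C)(C)C(C)(C)C)C=C | intermediate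
17 | lithium salt of the cyclized organomercury acetate: 18 with CH2HgOAc in place of the C8 methyl group (not isolated) | [Li+].[O-]C(=O)[C@H](C)[C@H](OCc1ccccc1)[C@@]2(C)O[C@@H](C[Hg]OC(C)=O)[C@H](O[Si](C)(C)C(C)(C)C)[C@@H](C)[C@@H]2O[Si](C)(C)C(C)(C)C | intermediate
18 | (2R,3S)-3-(benzyloxy)-3-[(2R,3S,4R,5R,6S)-3,5-bis(tert-butyldimethylsilyloxy)-2,4,6-trimethyloxan-2-yl]-2-methylpropanoic acid | OC(=O)[C@H](C)[C@H](OCc1ccccc1)[C@@]2(C)O[C@@H](C)[C@H](O[Si](C)(C)C(C)(C)C)[C@@H](C)[C@@H]2O[Si](C)(C)C(C)(C)C | intermediate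
19 | (2R,3S)-3-[(2R,3S,4R,5R,6S)-3,5-bis(tert-butyldimethylsilyloxy)-2,4,6-trimethyloxan-2-yl]-3-hydroxy-2-methylpropanoic acid | OC(=O)[C@H](C)[C@H](O)[C@@]2(C)O[C@@H](C)[C@H](O[Si](C)(C)C(C)(C)C)[C@@H](C)[C@@H]2O[Si](C)(C)C(C)(C)C | intermediate
20 | (2R,3S)-3-acetoxy-3-[(2R,3S,4R,5R,6S)-3,5-bis(tert-butyldimethylsilyloxy)-2,4,6-trimethyloxan-2-yl]-2-methylpropanoic acid | OC(=O)[C@H](C)[C@H](OC(C)=O)[C@@]2(C)O[C@@H](C)[C@H](O[Si](C)(C)C(C)(C)C)[C@@H](C)[C@@H]2O[Si](C)(C)C(C)(C)C | intermediate
21 | (2R,3S)-3-acetoxy-3-[(2S,3S,4R,5R,6S)-3,5-dihydroxy-2,4,6-trimethyloxan-2-yl]-2-methylpropanoic acid (not isolated) | OC(=O)[C@H](C)[C@H](OC(C)=O)[C@@]2(C)O[C@@H](C)[C@H](O)[C@@H](C)[C@@H]2O | intermediate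
22 | (3R,4S,4aS,6S,7R,8R,8aS)-7-hydroxy-3,4a,6,8-tetramethyl-2-oxooctahydropyrano[3,2-b]pyran-4-yl acetate | O[C@@H]1[C@@H](C)[C@@H]2OC(=O)[C@H](C)[C@H](OC(C)=O)[C@@]2(C)O[C@H]1C | intermediate
23 | propiolic acid | C#CC(=O)O | starting material
24 | tributyltin hydride | CCCC[SnH](CCCC)CCCC | starting material
25 | tributylstannyl (Z)-3-(tributylstannyl)prop-2-enoate (not isolated) | CCCC[Sn](CCCC)(CCCC)/C=C\C(=O)O[Sn](CCCC)(CCCC)CCCC | intermediate
26 | (Z)-3-(tributylstannyl)prop-2-enoic acid | CCCC[Sn](CCCC)(CCCC)/C=C\C(=O)O | intermediate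
27 | (3R,4S,4aS,6S,7R,8R,8aS)-4-acetoxy-3,4a,6,8-tetramethyl-2-oxooctahydropyrano[3,2-b]pyran-7-yl (Z)-3-(tributylstannyl)prop-2-enoate | CCCC[Sn](CCCC)(CCCC)/C=C\C(=O)O[C@@H]1[C@@H](C)[C@@H]2OC(=O)[C@H](C)[C@H](OC(C)=O)[C@@]2(C)O[C@H]1C | intermediate
28 | heptanoyl chloride | CCCCCCC(=O)Cl | starting material
29 | Botcinin J | CCCCCCC(=O)/C=C\C(=O)O[C@@H]1[C@@H](C)[C@@H]2OC(=O)[C@H](C)[C@H](OC(C)=O)[C@@]2(C)O[C@H]1C | target

Total step count: 16. Longest linear sequence: 14 (steps 1–6, 8–13, 15, 16); steps 7 and 14 are single-step side branches.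

Steps most likely to fail

The key cycloaddition (step 8) carries the highest risk. The hindered ketoketene may be captured too slowly by the 1,2-disubstituted enol ether, so that dimerization or intramolecular capture by the vinyl group competes. The facial selectivity at C4 relative to C5 may also be low, because it rests on a conformational argument and not on a rigid element. The fallback sets out from 9: via 12 the acid is converted into the amide of trans-2,5-dimethylpyrrolidine (the matched enantiomer), amide F1. Tf2O with 2,4,6-collidine in CH2Cl2 turns it into the keteniminium triflate F2, a much stronger electrophile whose C2-symmetric amine adds reagent control over the C4 face (the amine enantiomer is chosen by trial). Its [2+2] cycloaddition with 11 would give the cyclobutaniminium triflate F3, and hydrolysis with aqueous NaHCO3 comes back to the route at 14.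

The second risk is the telescoped saponification, oxymercuration and demercuration (step 10). The tertiary hydroxyl may add slowly, the oxymercuration may revert during the borohydride reduction and give back the alkene, or the C8 configuration may erode. The fallback sets out from 15: after the same saponification, an irreversible iodonium-triggered etherification (I2, NaHCO3, MeCN, 0 °C) would give the iodomethyl oxane acid F4, and radical deiodination (Bu3SnH, AIBN, toluene, 80 °C) comes back to the route at 18.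

The third risk is the final acylation of the vinylstannane (step 16). Transmetalation of the electron-poor stannane may be slow, and the cis enedione may isomerize to trans under palladium catalysis. The fallback sets out from 22: it is esterified directly with preformed (Z)-4-oxodec-2-enoic acid F5, made in one step from commercial 2-hexylfuran (CCCCCCc1ccco1) with NaClO2/NaH2PO4 in aqueous tert-butanol. The coupling with 2-methyl-6-nitrobenzoic anhydride, Et3N and DMAP (CH2Cl2, 0 °C) comes back to the route at 29.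

Further compounds
F1 | step 8 | trans-2,5-dimethylpyrrolidine amide of acid 9 (configuration of the amine not encoded in the SMILES of F1–F3) | O=C([C@H](C)[C@@H](O[Si](C)(C)C(C)(C)C)[C@H](C)[C@@H](O[Si](C)(C)C(C)(C)C)C=C)N1C(C)CCC1C
F2 | step 8 | keteniminium triflate derived from F1 | CC(=C=[N+]1C(C)CCC1C)[C@@H](O[Si](C)(C)C(C)(C)C)[C@H](C)[C@@H](O[Si](C)(C)C(C)(C)C)C=C.[O-]S(=O)(=O)C(F)(F)F
F3 | step 8 | cyclobutaniminium triflate (iminium form of 14) | C1(=[N+]2C(C)CCC2C)[C@H](C)[C@H](OCc3ccccc3)[C@]1(C)[C@@H](O[Si](C)(C)C(C)(C)C)[C@H](C)[C@@H](O[Si](C)(C)C(C)(C)C)C=C.[O-]S(=O)(=O)C(F)(F)F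
F4 | step 10 | (2R,3S)-3-(benzyloxy)-3-[3,5-bis(tert-butyldimethylsilyloxy)-6-(iodomethyl)-2,4-dimethyloxan-2-yl]-2-methylpropanoic acid (ring configuration as in 18) | OC(=O)[C@H](C)[C@H](OCc1ccccc1)[C@@]2(C)O[C@@H](CI)[C@H](O[Si](C)(C)C(C)(C)C)[C@@H](C)[C@@H]2O[Si](C)(C)C(C)(C)C
F5 | step 16 | (Z)-4-oxodec-2-enoic acid | CCCCCCC(=O)/C=C\C(=O)O
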